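## Retrosynthetic overview

- The strategy rests on ring A of the flavonol. C5, C7 and C8a each carry oxygen, and C8 carries the quaternary carbon of the 1,1-dimethylallyl group; C8 lies between O7 and O8a and para to O5.
- Ring C is opened last, by Algar–Flynn–Oyamada disconnection (O1–C2 and C3–OH) to a 2'-hydroxychalcone. This oxidative closure supplies the C3 hydroxyl, which a plain diketone cyclisation would not. The chalcone comes from a ring A 2-hydroxyacetophenone and a ring B aldehyde, made from 3-bromo-4,5-dihydroxybenzaldehyde by acetal protection and Stille prenylation.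
- The acetyl group at C4a is traced back to ortho-formylation of the O8a phenol, methyl addition and oxidation. That phenol comes from the benzannulation product by masking O7 as its methoxymethyl ether and removing the silyl group from O8a.
- Ring A is disconnected by Danheiser benzannulation into 3-[2-(trimethylsilyl)ethoxy]cyclobutenone and the triisopropylsilyl ynol ether that already carries the 1,1-dimethylallyl group. The ynol ether comes from Kowalski homologation of ethyl 2,2-dimethylbut-3-enoate.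
- Order of ring formation: ring A (benzannulation), ring B brought in intact, ring C (oxidative cyclisation).

Key step: step 4

Remark: the target has no stereocentre. Flavone numbering (O1, C2, C3, C4, C4a, C5 to C8, C8a) and ring letters A, B and C are used throughout. Reagents named without a compound number are taken as commercial.

## Route

Step 1
Reactants: 1 2,2-dimethylbut-3-enoic acid
Product: 2 ethyl 2,2-dimethylbut-3-enoate
Conditions: EtI, K2CO3, DMF, rt
Reagents that add atoms: iodoethane, CCI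
Why: SN2 O-alkylation of the potassium carboxylate esterifies the hindered, non-enolisable acid without acid catalysis and leaves the vinyl group alone.

Step 2
Reactants: 2 ethyl 2,2-dimethylbut-3-enoate
Product: 5 triisopropyl[(3,3-dimethylpent-4-en-1-yn-1-yl)oxy]silane, via lithium dibromoenolate 3 (not isolated), via lithium ynolate 4 (not isolated)
Conditions: CH2Br2, lithium 2,2,6,6-tetramethylpiperidide, THF, −78 °C; LiN(SiMe3)2; n-BuLi, −78 °C → rt; iPr3SiOTf, −78 → 0 °C
Reagents that add atoms: dibromomethane, BrCBr; triisopropylsilyl trifluoromethanesulfonate, CC(C)[Si](C(C)C)(C(C)C)OS(=O)(=O)C(F)(F)F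
Why: Kowalski ester homologation: dibromomethyllithium adds to the ester, the dibromoketone enolate undergoes bromine–lithium exchange and 1,2-shift of the tert-alkyl group to the lithium ynolate, and the bulky silyl triflate should trap it on oxygen.

Step 3
Reactants: 6 3-ethoxycyclobut-2-en-1-one; 7 2-(trimethylsilyl)ethanol
Product: 8 3-[2-(trimethylsilyl)ethoxy]cyclobut-2-en-1-one
Conditions: 7 (3 equiv), camphor-10-sulfonic acid (5 mol %), toluene, 35 °C, 80 mbar (EtOH removed)
Reagents that add atoms: none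
Why: Acid-catalysed addition–elimination at C3 of the vinylogous ester (transetherification), driven by removal of ethanol and run below the temperature at which the cyclobutenone opens, should exchange the alkoxy group.

Step 4
Reactants: 8 3-[2-(trimethylsilyl)ethoxy]cyclobut-2-en-1-one; 5 triisopropyl[(3,3-dimethylpent-4-en-1-yn-1-yl)oxy]silane
Product: 13 2-(2-methylbut-3-en-2-yl)-3-(triisopropylsilyloxy)-5-[2-(trimethylsilyl)ethoxy]phenol, via vinylketene 9 (not isolated), via vinylcyclobutenone 10 (not isolated), via dienylketene 11 (not isolated), via cyclohexadienone 12 (not isolated)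
Conditions: 5 (1 equiv), 8 (1.5 equiv), toluene, 80 °C then 110 °C, sealed tube, under argon
Reagents that add atoms: none
Why: Thermal four-electron electrocyclic opening of 8 gives alkoxy vinylketene 9, whose ketene C=C adds across the siloxyalkyne in a regiospecific [2+2] cycloaddition to give 4-vinylcyclobutenone 10; this makes C7–C8 and C8a–C4a. Compound 10 opens again to dienylketene 11, which closes ring A by six-electron electrocyclisation (C6–C7) to cyclohexadienone 12 and tautomerises to phenol 13. The closest known reaction type is the Danheiser benzannulation of cyclobutenones with trialkylsiloxyalkynes, here applied to a tert-alkyl ynol ether and a 3-alkoxycyclobutenone. No stereocentre survives, since the single centre of 10 is lost on ring opening. The step needs only regioselectivity in the [2+2] event, and the polarisation of the ynol ether secures it: its nucleophilic carbon, the one bearing the tert-alkyl group, bonds to the electrophilic ketene carbonyl carbon, so the free hydroxyl (O7) and the silyl ether (O8a) flank C8 and the alkyl ether (O5) sits para to it. The quaternary carbon arrives with the alkyne, so no aryl-to-quaternary bond is made on an arene; the price is a slower cycloaddition, met by an excess of 8 and staged heating.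

Step 5
Reactants: 13 2-(2-methylbut-3-en-2-yl)-3-(triisopropylsilyloxy)-5-[2-(trimethylsilyl)ethoxy]phenol
Product: 14 triisopropyl{3-(methoxymethoxy)-2-(2-methylbut-3-en-2-yl)-5-[2-(trimethylsilyl)ethoxy]phenoxy}silane
Conditions: NaH, MOMCl, DMF, 0 °C → rt
Reagents that add atoms: chloromethyl methyl ether, COCCl
Why: Williamson-type O-alkylation of the sodium phenoxide (O7) with the reactive alpha-chloro ether should proceed despite the ortho quaternary group, and both silyl groups are stable to these conditions.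

Step 6
Reactants: 14 triisopropyl{3-(methoxymethoxy)-2-(2-methylbut-3-en-2-yl)-5-[2-(trimethylsilyl)ethoxy]phenoxy}silane
Product: 15 3-(methoxymethoxy)-2-(2-methylbut-3-en-2-yl)-5-[2-(trimethylsilyl)ethoxy]phenol
Conditions: Bu4NF (1.1 equiv), THF, 0 °C
Reagents that add atoms: none
Why: Fluoride desilylation cleaves the aryl triisopropylsilyl ether at 0 °C, whereas the aryl 2-(trimethylsilyl)ethyl ether needs heating for its beta-elimination and the acetal is inert, so only O8a should be freed.

Step 7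
Reactants: 15 3-(methoxymethoxy)-2-(2-methylbut-3-en-2-yl)-5-[2-(trimethylsilyl)ethoxy]phenol
Product: 16 2-hydroxy-4-(methoxymethoxy)-3-(2-methylbut-3-en-2-yl)-6-[2-(trimethylsilyl)ethoxy]benzaldehyde
Conditions: MgCl2, Et3N, (CH2O)n, MeCN, 80 °C
Reagents that add atoms: paraformaldehyde (as formaldehyde), C=O
Why: Magnesium-mediated ortho-formylation (Casnati–Skattebøl) delivers formaldehyde from the magnesium phenoxide to the ortho carbon through a six-membered chelate and a second formaldehyde oxidises the benzylic alkoxide; C8 is blocked, so only C4a reacts and the para carbon C6 is not touched.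

Step 8
Reactants: 16 2-hydroxy-4-(methoxymethoxy)-3-(2-methylbut-3-en-2-yl)-6-[2-(trimethylsilyl)ethoxy]benzaldehyde
Product: 17 2-(1-hydroxyethyl)-5-(methoxymethoxy)-6-(2-methylbut-3-en-2-yl)-3-[2-(trimethylsilyl)ethoxy]phenol (racemic)
Conditions: MeMgBr (3 equiv), THF, 0 °C → rt
Reagents that add atoms: methylmagnesium bromide, C[Mg]Br
Why: Grignard 1,2-addition to the aldehyde of the magnesium phenoxide (the first equivalent is consumed by the phenol) should give the benzylic alcohol as a racemate, and its stereocentre is erased in step 9.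

Step 9
Reactants: 17 2-(1-hydroxyethyl)-5-(methoxymethoxy)-6-(2-methylbut-3-en-2-yl)-3-[2-(trimethylsilyl)ethoxy]phenol
Product: 18 1-{2-hydroxy-4-(methoxymethoxy)-3-(2-methylbut-3-en-2-yl)-6-[2-(trimethylsilyl)ethoxy]phenyl}ethan-1-one
Conditions: MnO2 (activated, excess), CH2Cl2, rt
Reagents that add atoms: none
Why: Selective MnO2 oxidation of the benzylic alcohol should give the hydrogen-bonded 2-hydroxyacetophenone without touching the alkenes, the acetal or the silyl group.

Step 10
Reactants: 19 3-bromo-4,5-dihydroxybenzaldehyde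
Product: 20 3-bromo-4,5-bis(methoxymethoxy)benzaldehyde
Conditions: MOMCl, iPr2NEt, CH2Cl2, 0 °C → rt
Reagents that add atoms: chloromethyl methyl ether, COCCl
Why: Base-mediated O-alkylation of both phenols gives acetal ethers that survive cross-coupling, aldol condensation and alkaline peroxide and are removed by mild acid at the end.

Step 11
Reactants: 20 3-bromo-4,5-bis(methoxymethoxy)benzaldehyde
Product: 21 3,4-bis(methoxymethoxy)-5-(3-methylbut-2-en-1-yl)benzaldehyde
Conditions: tributyl(3-methylbut-2-en-1-yl)stannane, Pd(PPh3)4 (5 mol %), DMF, 90 °C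
Reagents that add atoms: tributyl(3-methylbut-2-en-1-yl)stannane, CCCC[Sn](CCCC)(CCCC)CC=C(C)C
Why: Migita–Kosugi–Stille coupling: zerovalent palladium inserts into the aryl–bromine bond, the allyl group is transferred from tin and reductive elimination at the unsubstituted allyl terminus should give the linear prenyl arene, with the aldehyde tolerated.

Step 12
Reactants: 18 1-{2-hydroxy-4-(methoxymethoxy)-3-(2-methylbut-3-en-2-yl)-6-[2-(trimethylsilyl)ethoxy]phenyl}ethan-1-one; 21 3,4-bis(methoxymethoxy)-5-(3-methylbut-2-en-1-yl)benzaldehyde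
Product: 22 (E)-1-{2-hydroxy-4-(methoxymethoxy)-3-(2-methylbut-3-en-2-yl)-6-[2-(trimethylsilyl)ethoxy]phenyl}-3-[3,4-bis(methoxymethoxy)-5-(3-methylbut-2-en-1-yl)phenyl]prop-2-en-1-one
Conditions: KOH, EtOH–H2O, rt
Reagents that add atoms: none
Why: Claisen–Schmidt aldol condensation: the ketone enolate adds to the non-enolisable aldehyde and E1cB dehydration gives the chalcone, the E geometry being the thermodynamic outcome.

Step 13
Reactants: 22 (E)-1-{2-hydroxy-4-(methoxymethoxy)-3-(2-methylbut-3-en-2-yl)-6-[2-(trimethylsilyl)ethoxy]phenyl}-3-[3,4-bis(methoxymethoxy)-5-(3-methylbut-2-en-1-yl)phenyl]prop-2-en-1-one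
Product: 24 3-hydroxy-7-(methoxymethoxy)-8-(2-methylbut-3-en-2-yl)-2-[3,4-bis(methoxymethoxy)-5-(3-methylbut-2-en-1-yl)phenyl]-5-[2-(trimethylsilyl)ethoxy]-4H-chromen-4-one, via trans-dihydroflavonol 23 (not isolated)
Conditions: H2O2 (30% aq), NaOH (aq), MeOH, 0 °C → rt
Reagents that add atoms: hydrogen peroxide, OO
Why: Algar–Flynn–Oyamada reaction: the 2'-phenoxide closes ring C by 6-endo oxa-Michael addition (O1–C2) while hydrogen peroxide hydroxylates the enolate at C3 to the racemic trans-dihydroflavonol, which the same alkaline peroxide dehydrogenates to the achiral flavonol; the isolated alkenes are inert to nucleophilic hydroperoxide.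

Step 14
Reactants: 24 3-hydroxy-7-(methoxymethoxy)-8-(2-methylbut-3-en-2-yl)-2-[3,4-bis(methoxymethoxy)-5-(3-methylbut-2-en-1-yl)phenyl]-5-[2-(trimethylsilyl)ethoxy]-4H-chromen-4-one
Product: 25 3,5-dihydroxy-7-(methoxymethoxy)-8-(2-methylbut-3-en-2-yl)-2-[3,4-bis(methoxymethoxy)-5-(3-methylbut-2-en-1-yl)phenyl]-4H-chromen-4-one
Conditions: Bu4NF (5 equiv), DMF, 60 °C, under argon
Reagents that add atoms: none
Why: Fluoride attack on silicon triggers beta-elimination of the 2-(trimethylsilyl)ethyl ether, the C5 phenoxide peri to the carbonyl being a good leaving group, while the acetals keep the catechol and O7 masked under the basic conditions.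

Step 15
Reactants: 25 3,5-dihydroxy-7-(methoxymethoxy)-8-(2-methylbut-3-en-2-yl)-2-[3,4-bis(methoxymethoxy)-5-(3-methylbut-2-en-1-yl)phenyl]-4H-chromen-4-one
Product: 26 2-[3,4-dihydroxy-5-(3-methylbut-2-en-1-yl)phenyl]-3,5,7-trihydroxy-8-(2-methylbut-3-en-2-yl)-4H-chromen-4-one (CNP0196880.0)
Conditions: HCl (3 M aq), MeOH, rt → 40 °C
Reagents that add atoms: none
Why: Acid-catalysed methanolysis of the three methoxymethyl acetals through oxocarbenium ions, under dilute and cool conditions, should free the phenols before the prenyl and 1,1-dimethylallyl groups can be protonated and cyclise onto the neighbouring hydroxyls.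

## Compound list

1 | 2,2-dimethylbut-3-enoic acid | C=CC(C)(C)C(=O)O | starting material
2 | ethyl 2,2-dimethylbut-3-enoate | C=CC(C)(C)C(=O)OCC | intermediate
3 | lithium 1,1-dibromo-3,3-dimethylpenta-1,4-dien-2-olate (not isolated) | [Li]OC(=C(Br)Br)C(C)(C)C=C | intermediate
4 | lithium 3,3-dimethylpent-4-en-1-yn-1-olate (not isolated) | [Li]OC#CC(C)(C)C=C | intermediate
5 | triisopropyl[(3,3-dimethylpent-4-en-1-yn-1-yl)oxy]silane | C=CC(C)(C)C#CO[Si](C(C)C)(C(C)C)C(C)C | intermediate
6 | 3-ethoxycyclobut-2-en-1-one | CCOC1=CC(=O)C1 | starting material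
7 | 2-(trimethylsilyl)ethanol | C[Si](C)(C)CCO | starting material
8 | 3-[2-(trimethylsilyl)ethoxy]cyclobut-2-en-1-one | O=C1C=C(OCC[Si](C)(C)C)C1 | intermediate
9 | 3-[2-(trimethylsilyl)ethoxy]buta-1,3-dien-1-one (vinylketene, not isolated) | O=C=CC(=C)OCC[Si](C)(C)C | intermediate
10 | 2-(2-methylbut-3-en-2-yl)-3-(triisopropylsilyloxy)-4-{1-[2-(trimethylsilyl)ethoxy]ethenyl}cyclobut-2-en-1-one (racemic, not isolated) | O=C1C(C(C)(C)C=C)=C(O[Si](C(C)C)(C(C)C)C(C)C)C1C(=C)OCC[Si](C)(C)C | intermediate
11 | (3E)-2-(2-methylbut-3-en-2-yl)-3-(triisopropylsilyloxy)-5-[2-(trimethylsilyl)ethoxy]hexa-1,3,5-trien-1-one (dienylketene with ketene and vinyl groups cis, not isolated) | O=C=C(C(C)(C)C=C)/C(O[Si](C(C)C)(C(C)C)C(C)C)=C\C(=C)OCC[Si](C)(C)C | intermediate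
12 | 2-(2-methylbut-3-en-2-yl)-3-(triisopropylsilyloxy)-5-[2-(trimethylsilyl)ethoxy]cyclohexa-2,4-dien-1-one (not isolated) | O=C1CC(OCC[Si](C)(C)C)=CC(O[Si](C(C)C)(C(C)C)C(C)C)=C1C(C)(C)C=C | intermediate
13 | 2-(2-methylbut-3-en-2-yl)-3-(triisopropylsilyloxy)-5-[2-(trimethylsilyl)ethoxy]phenol | C=CC(C)(C)c1c(O)cc(OCC[Si](C)(C)C)cc1O[Si](C(C)C)(C(C)C)C(C)C | intermediate
14 | triisopropyl{3-(methoxymethoxy)-2-(2-methylbut-3-en-2-yl)-5-[2-(trimethylsilyl)ethoxy]phenoxy}silane | C=CC(C)(C)c1c(OCOC)cc(OCC[Si](C)(C)C)cc1O[Si](C(C)C)(C(C)C)C(C)C | intermediate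
15 | 3-(methoxymethoxy)-2-(2-methylbut-3-en-2-yl)-5-[2-(trimethylsilyl)ethoxy]phenol | C=CC(C)(C)c1c(OCOC)cc(OCC[Si](C)(C)C)cc1O | intermediate
16 | 2-hydroxy-4-(methoxymethoxy)-3-(2-methylbut-3-en-2-yl)-6-[2-(trimethylsilyl)ethoxy]benzaldehyde | C=CC(C)(C)c1c(OCOC)cc(OCC[Si](C)(C)C)c(C=O)c1O | intermediate
17 | 2-(1-hydroxyethyl)-5-(methoxymethoxy)-6-(2-methylbut-3-en-2-yl)-3-[2-(trimethylsilyl)ethoxy]phenol (racemic) | C=CC(C)(C)c1c(OCOC)cc(OCC[Si](C)(C)C)c(C(C)O)c1O | intermediate
18 | 1-{2-hydroxy-4-(methoxymethoxy)-3-(2-methylbut-3-en-2-yl)-6-[2-(trimethylsilyl)ethoxy]phenyl}ethan-1-one | C=CC(C)(C)c1c(OCOC)cc(OCC[Si](C)(C)C)c(C(C)=O)c1O | intermediate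
19 | 3-bromo-4,5-dihydroxybenzaldehyde | O=Cc1cc(O)c(O)c(Br)c1 | starting material
20 | 3-bromo-4,5-bis(methoxymethoxy)benzaldehyde | O=Cc1cc(OCOC)c(OCOC)c(Br)c1 | intermediate
21 | 3,4-bis(methoxymethoxy)-5-(3-methylbut-2-en-1-yl)benzaldehyde | O=Cc1cc(OCOC)c(OCOC)c(CC=C(C)C)c1 | intermediate
22 | (E)-1-{2-hydroxy-4-(methoxymethoxy)-3-(2-methylbut-3-en-2-yl)-6-[2-(trimethylsilyl)ethoxy]phenyl}-3-[3,4-bis(methoxymethoxy)-5-(3-methylbut-2-en-1-yl)phenyl]prop-2-en-1-one | C=CC(C)(C)c1c(OCOC)cc(OCC[Si](C)(C)C)c(C(=O)/C=C/c2cc(OCOC)c(OCOC)c(CC=C(C)C)c2)c1O | intermediate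
23 | trans-3-hydroxy-7-(methoxymethoxy)-8-(2-methylbut-3-en-2-yl)-2-[3,4-bis(methoxymethoxy)-5-(3-methylbut-2-en-1-yl)phenyl]-5-[2-(trimethylsilyl)ethoxy]chroman-4-one (racemic; the 2R,3R enantiomer is drawn; not isolated) | O=C1[C@H](O)[C@@H](c2cc(OCOC)c(OCOC)c(CC=C(C)C)c2)Oc2c(C(C)(C)C=C)c(OCOC)cc(OCC[Si](C)(C)C)c12 | intermediate
24 | 3-hydroxy-7-(methoxymethoxy)-8-(2-methylbut-3-en-2-yl)-2-[3,4-bis(methoxymethoxy)-5-(3-methylbut-2-en-1-yl)phenyl]-5-[2-(trimethylsilyl)ethoxy]-4H-chromen-4-one | C=CC(C)(C)c1c(OCOC)cc(OCC[Si](C)(C)C)c2c(=O)c(O)c(-c3cc(OCOC)c(OCOC)c(CC=C(C)C)c3)oc12 | intermediate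
25 | 3,5-dihydroxy-7-(methoxymethoxy)-8-(2-methylbut-3-en-2-yl)-2-[3,4-bis(methoxymethoxy)-5-(3-methylbut-2-en-1-yl)phenyl]-4H-chromen-4-one | C=CC(C)(C)c1c(OCOC)cc(O)c2c(=O)c(O)c(-c3cc(OCOC)c(OCOC)c(CC=C(C)C)c3)oc12 | intermediate
26 | 2-[3,4-dihydroxy-5-(3-methylbut-2-en-1-yl)phenyl]-3,5,7-trihydroxy-8-(2-methylbut-3-en-2-yl)-4H-chromen-4-one | C=CC(C)(C)c1c(O)cc(O)c2c(=O)c(O)c(-c3cc(O)c(O)c(CC=C(C)C)c3)oc12 | target

## Step count

Total steps: 15.
Longest linear sequence: 12 steps (steps 1, 2, 4, 5, 6, 7, 8, 9, 12, 13, 14, 15, from acid 1).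

## Steps most likely to fail

**Step 4 (key benzannulation).** The bimolecular [2+2] capture of the vinylketene by the tert-alkyl-substituted alkyne may be too slow. Ketene self-condensation, or acylation of the product phenol by the ketene, could then outrun ring formation.

The fallback makes the aryl-to-quaternary bond by aromatic Claisen rearrangement on an acylphloroglucinol instead. It sets out from alcohol 7, with commercial 2',4',6'-trihydroxyacetophenone as an added starting material, and comes back to the route at acetophenone 18, so steps 5 to 9 are not needed. The non-chelated 4'-hydroxyl is alkylated with 1-bromo-3-methylbut-2-ene (K2CO3, acetone) to give 1-{2,6-dihydroxy-4-[(3-methylbut-2-en-1-yl)oxy]phenyl}ethan-1-one F1. Mitsunobu etherification with 7 (PPh3, diisopropyl azodicarboxylate, THF) of one of the two equivalent ortho hydroxyls gives 1-{2-hydroxy-4-[(3-methylbut-2-en-1-yl)oxy]-6-[2-(trimethylsilyl)ethoxy]phenyl}ethan-1-one F2. Heating in N,N-diethylaniline at about 190 °C should bring about the [3,3] shift of the prenyl ether with allylic inversion, steered to C3' by the bond fixation of the chelated hydroxyketone, to give 1-{2,4-dihydroxy-3-(2-methylbut-3-en-2-yl)-6-[2-(trimethylsilyl)ethoxy]phenyl}ethan-1-one F3. Selective methoxymethylation of the free, non-chelated 4'-hydroxyl (MOMCl, iPr2NEt, CH2Cl2) then gives 18.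

**Step 2 (Kowalski homologation).** Addition of dibromomethyllithium to the alpha-quaternary ester may be sluggish, and the rearrangement to the ynolate incomplete, so that little ynolate is available for silylation.

The fallback makes the same ynolate by oxidation of an acetylide. It sets out from ester 2 and comes back at siloxyalkyne 5 through ynolate 4. Reduction with iBu2AlH (CH2Cl2, −78 °C) gives 2,2-dimethylbut-3-enal F4. Corey–Fuchs olefination (CBr4, PPh3, CH2Cl2) gives 1,1-dibromo-3,3-dimethylpenta-1,4-diene F5. Treatment with n-BuLi (2 equiv, THF, −78 °C) gives lithium 3,3-dimethylpent-4-en-1-yn-1-ide F6, which is oxidised in the same flask with lithium tert-butyl peroxide (from t-BuOOH and LiN(SiMe3)2) to ynolate 4 and silylated with iPr3SiOTf to give 5.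

**Step 13 (Algar–Flynn–Oyamada).** Closure of the phenoxide onto the alpha-carbon, the five-membered aurone pathway, may compete with the six-membered closure because of the alkoxy group at C6' of the chalcone.

The fallback builds ring C by Baker–Venkataraman chemistry and oxidises C3 afterwards. It sets out from acetophenone 18 and aldehyde 21 and comes back at flavonol 24. Pinnick oxidation of 21 (NaClO2, NaH2PO4, 2-methylbut-2-ene, t-BuOH–H2O) gives 3,4-bis(methoxymethoxy)-5-(3-methylbut-2-en-1-yl)benzoic acid F7. Esterification of the phenol of 18 with F7 (1-ethyl-3-(3-dimethylaminopropyl)carbodiimide, 4-dimethylaminopyridine, CH2Cl2) gives 2-acetyl-3-[2-(trimethylsilyl)ethoxy]-5-(methoxymethoxy)-6-(2-methylbut-3-en-2-yl)phenyl 3,4-bis(methoxymethoxy)-5-(3-methylbut-2-en-1-yl)benzoate F8. Baker–Venkataraman acyl shift (KOt-Bu, THF) gives 1-{2-hydroxy-4-(methoxymethoxy)-3-(2-methylbut-3-en-2-yl)-6-[2-(trimethylsilyl)ethoxy]phenyl}-3-[3,4-bis(methoxymethoxy)-5-(3-methylbut-2-en-1-yl)phenyl]propane-1,3-dione F9. Cyclodehydration with catalytic p-toluenesulfonic acid in toluene at 60 °C gives 7-(methoxymethoxy)-8-(2-methylbut-3-en-2-yl)-2-[3,4-bis(methoxymethoxy)-5-(3-methylbut-2-en-1-yl)phenyl]-5-[2-(trimethylsilyl)ethoxy]-4H-chromen-4-one F10. Lithiation at C3 with LiN(iPr)2 (THF, −78 °C), boration with B(OMe)3 and oxidation with H2O2 then give 24.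

## Further compounds

F1 | step 4 | 1-{2,6-dihydroxy-4-[(3-methylbut-2-en-1-yl)oxy]phenyl}ethan-1-one | CC(=O)c1c(O)cc(OCC=C(C)C)cc1O
F2 | step 4 | 1-{2-hydroxy-4-[(3-methylbut-2-en-1-yl)oxy]-6-[2-(trimethylsilyl)ethoxy]phenyl}ethan-1-one | CC(=O)c1c(O)cc(OCC=C(C)C)cc1OCC[Si](C)(C)C
F3 | step 4 | 1-{2,4-dihydroxy-3-(2-methylbut-3-en-2-yl)-6-[2-(trimethylsilyl)ethoxy]phenyl}ethan-1-one | CC(=O)c1c(O)c(C(C)(C)C=C)c(O)cc1OCC[Si](C)(C)C
F4 | step 2 | 2,2-dimethylbut-3-enal | C=CC(C)(C)C=O
F5 | step 2 | 1,1-dibromo-3,3-dimethylpenta-1,4-diene | C=CC(C)(C)C=C(Br)Br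
F6 | step 2 | lithium 3,3-dimethylpent-4-en-1-yn-1-ide | [Li]C#CC(C)(C)C=C
F7 | step 13 | 3,4-bis(methoxymethoxy)-5-(3-methylbut-2-en-1-yl)benzoic acid | OC(=O)c1cc(OCOC)c(OCOC)c(CC=C(C)C)c1
F8 | step 13 | 2-acetyl-3-[2-(trimethylsilyl)ethoxy]-5-(methoxymethoxy)-6-(2-methylbut-3-en-2-yl)phenyl 3,4-bis(methoxymethoxy)-5-(3-methylbut-2-en-1-yl)benzoate | C=CC(C)(C)c1c(OCOC)cc(OCC[Si](C)(C)C)c(C(C)=O)c1OC(=O)c1cc(OCOC)c(OCOC)c(CC=C(C)C)c1
F9 | step 13 | 1-{2-hydroxy-4-(methoxymethoxy)-3-(2-methylbut-3-en-2-yl)-6-[2-(trimethylsilyl)ethoxy]phenyl}-3-[3,4-bis(methoxymethoxy)-5-(3-methylbut-2-en-1-yl)phenyl]propane-1,3-dione | C=CC(C)(C)c1c(OCOC)cc(OCC[Si](C)(C)C)c(C(=O)CC(=O)c2cc(OCOC)c(OCOC)c(CC=C(C)C)c2)c1O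
F10 | step 13 | 7-(methoxymethoxy)-8-(2-methylbut-3-en-2-yl)-2-[3,4-bis(methoxymethoxy)-5-(3-methylbut-2-en-1-yl)phenyl]-5-[2-(trimethylsilyl)ethoxy]-4H-chromen-4-one | C=CC(C)(C)c1c(OCOC)cc(OCC[Si](C)(C)C)c2c(=O)cc(-c3cc(OCOC)c(OCOC)c(CC=C(C)C)c3)oc12
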